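**Retrosynthetic overview**
- The strategy rests on the furan ring of the benzofuran: C3 carries a one-carbon carbonyl group (the formyl carbon), and C2 carries both O1 and ring B (4-hydroxy-3-methoxyphenyl). Anti-oxypalladation of a diarylalkyne with CO capture at C3 installs this pattern in one operation.
- Target 13 ⇐ debenzylation, MnO2 oxidation of the C3 carbinol and hydride reduction ⇐ methyl benzofuran-3-carboxylate 10 ⇐ (O1–C2 and C3–CO bonds, furan ring) 2-(arylethynyl)phenol 9 + CO + MeOH.
- 9 ⇐ aminolysis of the aryl acetate of 8 ⇐ Sonogashira coupling of iodoarene 5 with alkyne 7. The phenol stays acetylated through the coupling, so the free alkynylphenol never meets the palladium and copper catalysts without CO.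
- 5 ⇐ eugenol 1 (hydroboration, ortho-iodination, diacetylation); 7 ⇐ O-benzylvanillin 6 (Ohira–Bestmann alkynylation).
- Ring order: rings A and B come from the starting materials; the furan ring is the only ring made (step 7).

Key step: step 7

Remark: the target has no stereocentre, so no stereocontrol is needed; 4-(benzyloxy)-3-methoxybenzaldehyde (O-benzylvanillin) is taken as a catalogue compound.

**Route**

Step 1
Reactants: 1 eugenol (4-allyl-2-methoxyphenol)
Product: 3 3-(4-hydroxy-3-methoxyphenyl)propan-1-ol, via bis(9-BBN) adduct 2 (not isolated)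
Conditions: 9-BBN (2.5 equiv), THF, 0 °C → rt; then aq. NaOH, H2O2, 0 °C → rt
Reagents that add atoms: 9-borabicyclo[3.3.1]nonane (9-BBN), B1C2CCCC1CCC2; hydrogen peroxide, OO
Why: Anti-Markovnikov hydroboration–oxidation of the terminal alkene, in which the bulky 9-BBN places boron on the terminal carbon and a second equivalent is taken up by the phenol as an aryloxyborane (adduct 2), after which alkaline H2O2 turns the C–B bond into the C–OH bond of 3 and the B–OAr bond is hydrolysed, so that no 9-BBN atom remains in 3.

Step 2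
Reactants: 3 3-(4-hydroxy-3-methoxyphenyl)propan-1-ol
Product: 4 3-(4-hydroxy-3-iodo-5-methoxyphenyl)propan-1-ol
Conditions: I2 (1.05 equiv), KI, NaHCO3, THF–H2O, 0 °C → rt
Reagents that add atoms: iodine, II
Why: Electrophilic aromatic iodination through the phenoxide should enter at the only free position ortho or para to the phenol oxygen (the other ortho carbon bears OMe, the para carbon the chain), and the primary alcohol is inert.

Step 3
Reactants: 4 3-(4-hydroxy-3-iodo-5-methoxyphenyl)propan-1-ol
Product: 5 3-(4-acetoxy-3-iodo-5-methoxyphenyl)propyl acetate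
Conditions: Ac2O (3 equiv), pyridine, DMAP (cat.), CH2Cl2, 0 °C → rt
Reagents that add atoms: acetic anhydride, CC(=O)OC(C)=O
Why: DMAP-catalysed O-acylation esterifies both hydroxyl groups, so the phenol is masked for the coupling and the side-chain alcohol is protected in the same operation.

Step 4
Reactants: 6 4-(benzyloxy)-3-methoxybenzaldehyde (O-benzylvanillin)
Product: 7 1-(benzyloxy)-4-ethynyl-2-methoxybenzene
Conditions: dimethyl (1-diazo-2-oxopropyl)phosphonate (1.3 equiv), K2CO3 (2 equiv), MeOH, 0 °C → rt
Reagents that add atoms: dimethyl (1-diazo-2-oxopropyl)phosphonate (Ohira–Bestmann reagent), COP(=O)(OC)C(=[N+]=[N-])C(C)=O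
Why: Seyferth–Gilbert homologation in the Ohira–Bestmann variant, in which methanolysis of the acetyl group frees the diazomethylphosphonate anion, olefination of the aldehyde gives a diazoalkene, and loss of N2 with 1,2-shift gives the terminal alkyne; the benzyl ether is stable to K2CO3 in MeOH.

Step 5
Reactants: 5 3-(4-acetoxy-3-iodo-5-methoxyphenyl)propyl acetate; 7 1-(benzyloxy)-4-ethynyl-2-methoxybenzene
Product: 8 3-[4-acetoxy-3-[(4-benzyloxy-3-methoxyphenyl)ethynyl]-5-methoxyphenyl]propyl acetate
Conditions: PdCl2(PPh3)2 (3 mol%), CuI (5 mol%), Et3N, THF, degassed, rt → 40 °C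
Reagents that add atoms: none
Why: Sonogashira coupling of an aryl iodide proceeds under mild conditions, and because the phenol is an acetate the coupled product cannot undergo the palladium/copper heteroannulation that would give the 3-unsubstituted benzofuran.

Step 6
Reactants: 8 3-[4-acetoxy-3-[(4-benzyloxy-3-methoxyphenyl)ethynyl]-5-methoxyphenyl]propyl acetate
Product: 9 3-[3-[(4-benzyloxy-3-methoxyphenyl)ethynyl]-4-hydroxy-5-methoxyphenyl]propyl acetate
Conditions: pyrrolidine (1.5 equiv), MeCN, 0 °C → rt
Reagents that add atoms: none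
Why: Chemoselective aminolysis of the aryl ester, since an aryloxide is a far better leaving group than an alkoxide, so the amine should cleave the phenolic acetate and leave the primary alkyl acetate, without metal or strong base that could close the alkynylphenol.

Step 7
Reactants: 9 3-[3-[(4-benzyloxy-3-methoxyphenyl)ethynyl]-4-hydroxy-5-methoxyphenyl]propyl acetate
Product: 10 methyl 5-(3-acetoxypropyl)-2-(4-benzyloxy-3-methoxyphenyl)-7-methoxybenzofuran-3-carboxylate
Conditions: PdCl2 (10 mol%), CuCl2 (3 equiv), NaOAc (4 equiv), CO (1 atm), MeOH, rt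
Reagents that add atoms: carbon monoxide, [C-]#[O+]; methanol, CO
Why: Divalent palladium binds the alkyne of 9 and the acetate-buffered phenol oxygen adds anti to it at the carbon that carries ring B, a 5-endo-dig oxypalladation that forms O1–C2, closes the furan ring and leaves a vinylpalladium at C3. CO inserts into that C–Pd bond and methanol cleaves the acylpalladium to the C3 methyl ester, releasing zerovalent palladium, which two equivalents of CuCl2 return to divalent palladium. The closest known reaction type is the palladium-catalysed oxidative cyclization–alkoxycarbonylation of 2-alkynylphenols to benzofuran-3-carboxylates. No stereocentre is created. Regiochemistry is fixed by geometry, since the ortho oxygen can reach only the distal alkyne carbon in a five-membered closure, and the donor-substituted ring B polarizes the alkyne further toward attack at that carbon. The selectivity the step needs is CO insertion over protodepalladation of the vinylpalladium, which would give the 3-unsubstituted benzofuran; NaOAc takes up the HCl formed, the CO atmosphere and excess CuCl2 keep the carbonylative cycle turning, the phenol is unmasked only at this stage, and leaving out carbonate base should keep the side-chain acetate intact in methanol.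

Step 8
Reactants: 10 methyl 5-(3-acetoxypropyl)-2-(4-benzyloxy-3-methoxyphenyl)-7-methoxybenzofuran-3-carboxylate
Product: 11 [2-(4-benzyloxy-3-methoxyphenyl)-5-(3-hydroxypropyl)-7-methoxybenzofuran-3-yl]methanol
Conditions: i-Bu2AlH (6 equiv), CH2Cl2, −78 → 0 °C; aq. potassium sodium tartrate
Reagents that add atoms: none
Why: Hydride reduction of both esters to primary alcohols with excess i-Bu2AlH; the benzyl ether, methyl ethers and benzofuran are inert, and the neutral tartrate work-up spares the acid-sensitive heteroaryl carbinol.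

Step 9
Reactants: 11 [2-(4-benzyloxy-3-methoxyphenyl)-5-(3-hydroxypropyl)-7-methoxybenzofuran-3-yl]methanol
Product: 12 2-(4-benzyloxy-3-methoxyphenyl)-5-(3-hydroxypropyl)-7-methoxybenzofuran-3-carbaldehyde
Conditions: activated MnO2 (15 equiv), CH2Cl2, rt
Reagents that add atoms: none
Why: MnO2 oxidation is selective for benzylic and heteroaryl carbinols, so the C3 hydroxymethyl group should go to the aldehyde while the saturated primary alcohol of the side chain is untouched and no over-oxidation occurs.

Step 10
Reactants: 12 2-(4-benzyloxy-3-methoxyphenyl)-5-(3-hydroxypropyl)-7-methoxybenzofuran-3-carbaldehyde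
Product: 13 2-(4-hydroxy-3-methoxyphenyl)-5-(3-hydroxypropyl)-7-methoxybenzofuran-3-carbaldehyde (target)
Conditions: BCl3 (1 M in CH2Cl2, 4 equiv), C6HMe5 (3 equiv), CH2Cl2, −78 °C; then MeOH, −78 °C → rt
Reagents that add atoms: none
Why: Lewis-acid cleavage of the aryl benzyl ether with pentamethylbenzene as a non-basic benzyl cation scavenger; at −78 °C the two methyl ethers and the aldehyde should survive, and the side-chain alcohol is held as a borate that methanol releases.

**Compound list**
1 | eugenol (4-allyl-2-methoxyphenol) | C=CCc1ccc(O)c(OC)c1 | starting material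
2 | 9-[3-[4-(9-borabicyclo[3.3.1]nonan-9-yloxy)-3-methoxyphenyl]propyl]-9-borabicyclo[3.3.1]nonane (bis(9-BBN) adduct) | COc1cc(CCCB2C3CCCC2CCC3)ccc1OB1C2CCCC1CCC2 | intermediate (not isolated)
3 | 3-(4-hydroxy-3-methoxyphenyl)propan-1-ol | COc1cc(CCCO)ccc1O | intermediate
4 | 3-(4-hydroxy-3-iodo-5-methoxyphenyl)propan-1-ol | COc1cc(CCCO)cc(I)c1O | intermediate
5 | 3-(4-acetoxy-3-iodo-5-methoxyphenyl)propyl acetate | COc1cc(CCCOC(C)=O)cc(I)c1OC(C)=O | intermediate
6 | 4-(benzyloxy)-3-methoxybenzaldehyde (O-benzylvanillin) | COc1cc(C=O)ccc1OCc1ccccc1 | starting material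
7 | 1-(benzyloxy)-4-ethynyl-2-methoxybenzene | COc1cc(C#C)ccc1OCc1ccccc1 | intermediate
8 | 3-[4-acetoxy-3-[(4-benzyloxy-3-methoxyphenyl)ethynyl]-5-methoxyphenyl]propyl acetate | COc1cc(CCCOC(C)=O)cc(C#Cc2ccc(OCc3ccccc3)c(OC)c2)c1OC(C)=O | intermediate
9 | 3-[3-[(4-benzyloxy-3-methoxyphenyl)ethynyl]-4-hydroxy-5-methoxyphenyl]propyl acetate | COc1cc(CCCOC(C)=O)cc(C#Cc2ccc(OCc3ccccc3)c(OC)c2)c1O | intermediate
10 | methyl 5-(3-acetoxypropyl)-2-(4-benzyloxy-3-methoxyphenyl)-7-methoxybenzofuran-3-carboxylate | COC(=O)c1c(-c2ccc(OCc3ccccc3)c(OC)c2)oc2c(OC)cc(CCCOC(C)=O)cc12 | intermediate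
11 | [2-(4-benzyloxy-3-methoxyphenyl)-5-(3-hydroxypropyl)-7-methoxybenzofuran-3-yl]methanol | OCc1c(-c2ccc(OCc3ccccc3)c(OC)c2)oc2c(OC)cc(CCCO)cc12 | intermediate
12 | 2-(4-benzyloxy-3-methoxyphenyl)-5-(3-hydroxypropyl)-7-methoxybenzofuran-3-carbaldehyde | O=Cc1c(-c2ccc(OCc3ccccc3)c(OC)c2)oc2c(OC)cc(CCCO)cc12 | intermediate
13 | 2-(4-hydroxy-3-methoxyphenyl)-5-(3-hydroxypropyl)-7-methoxybenzofuran-3-carbaldehyde | COc1cc(-c2oc3c(OC)cc(CCCO)cc3c2C=O)ccc1O | target

**Step count**
Total steps: 10. Longest linear sequence: 9 steps (from 1 through steps 1, 2, 3, 5, 6, 7, 8, 9 and 10 to 13).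

**Steps most likely to fail**

Step 7. Protodepalladation of the vinylpalladium may outrun CO insertion, or CuCl2 may oxidize or chlorinate the electron-rich phenol before cyclization. The fallback sets out from 9 and comes back at 10, and separates ring closure from carbonylation. Iodine with NaHCO3 in MeCN at rt should bring about 5-endo-dig iodocyclization of 9 to 3-[2-(4-benzyloxy-3-methoxyphenyl)-3-iodo-7-methoxybenzofuran-5-yl]propyl acetate F1. Palladium-catalysed methoxycarbonylation of the C3–I bond (Pd(OAc)2, dppf, Et3N, CO 1 atm, MeOH–DMF, 70 °C) should then give 10. The C3–Pd bond then arises by oxidative addition under basic conditions, where protodemetalation is not a competitor.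

Step 6. The amine may fail to discriminate between the two acetates, so that the alkyl acetate is partly lost and mixtures result. The fallback sets out from 8 and comes back at 11, and gives up the differentiation. K2CO3 in MeOH at rt removes both acetates to give 3-[3-[(4-benzyloxy-3-methoxyphenyl)ethynyl]-4-hydroxy-5-methoxyphenyl]propan-1-ol F2. The cyclization–carbonylation is then run on this alkynylphenol with its free side-chain alcohol under the conditions of step 7 (PdCl2, CuCl2, NaOAc, CO, MeOH, rt), and should give methyl 2-(4-benzyloxy-3-methoxyphenyl)-5-(3-hydroxypropyl)-7-methoxybenzofuran-3-carboxylate F3. Reduction with i-Bu2AlH then gives diol 11.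

Step 10. The Lewis acid may cleave a methyl ether, benzylate the electron-rich benzofuran, or convert the side-chain borate into a chloride. The fallback sets out from 10 and comes back at 13, and exchanges the benzyl ether for a silyl ether at the ester stage, where hydrogenolysis is harmless. Hydrogen over palladium on carbon (Pd/C) in EtOAc should give methyl 5-(3-acetoxypropyl)-2-(4-hydroxy-3-methoxyphenyl)-7-methoxybenzofuran-3-carboxylate F4. TIPSCl and imidazole in DMF should then give methyl 5-(3-acetoxypropyl)-7-methoxy-2-[3-methoxy-4-(triisopropylsilyloxy)phenyl]benzofuran-3-carboxylate F5. Reduction with i-Bu2AlH should give [5-(3-hydroxypropyl)-7-methoxy-2-[3-methoxy-4-(triisopropylsilyloxy)phenyl]benzofuran-3-yl]methanol F6. MnO2 in CH2Cl2 should oxidize it to 5-(3-hydroxypropyl)-7-methoxy-2-[3-methoxy-4-(triisopropylsilyloxy)phenyl]benzofuran-3-carbaldehyde F7. Bu4NF buffered with AcOH in THF at 0 °C should finally remove the silyl group to give 13.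

**Further compounds**
F1 | step 7 | 3-[2-(4-benzyloxy-3-methoxyphenyl)-3-iodo-7-methoxybenzofuran-5-yl]propyl acetate | COc1cc(CCCOC(C)=O)cc2c(I)c(-c3ccc(OCc4ccccc4)c(OC)c3)oc12
F2 | step 6 | 3-[3-[(4-benzyloxy-3-methoxyphenyl)ethynyl]-4-hydroxy-5-methoxyphenyl]propan-1-ol | COc1cc(CCCO)cc(C#Cc2ccc(OCc3ccccc3)c(OC)c2)c1O
F3 | step 6 | methyl 2-(4-benzyloxy-3-methoxyphenyl)-5-(3-hydroxypropyl)-7-methoxybenzofuran-3-carboxylate | COC(=O)c1c(-c2ccc(OCc3ccccc3)c(OC)c2)oc2c(OC)cc(CCCO)cc12
F4 | step 10 | methyl 5-(3-acetoxypropyl)-2-(4-hydroxy-3-methoxyphenyl)-7-methoxybenzofuran-3-carboxylate | COC(=O)c1c(-c2ccc(O)c(OC)c2)oc2c(OC)cc(CCCOC(C)=O)cc12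
F5 | step 10 | methyl 5-(3-acetoxypropyl)-7-methoxy-2-[3-methoxy-4-(triisopropylsilyloxy)phenyl]benzofuran-3-carboxylate | COC(=O)c1c(-c2ccc(O[Si](C(C)C)(C(C)C)C(C)C)c(OC)c2)oc2c(OC)cc(CCCOC(C)=O)cc12
F6 | step 10 | [5-(3-hydroxypropyl)-7-methoxy-2-[3-methoxy-4-(triisopropylsilyloxy)phenyl]benzofuran-3-yl]methanol | OCc1c(-c2ccc(O[Si](C(C)C)(C(C)C)C(C)C)c(OC)c2)oc2c(OC)cc(CCCO)cc12
F7 | step 10 | 5-(3-hydroxypropyl)-7-methoxy-2-[3-methoxy-4-(triisopropylsilyloxy)phenyl]benzofuran-3-carbaldehyde | O=Cc1c(-c2ccc(O[Si](C(C)C)(C(C)C)C(C)C)c(OC)c2)oc2c(OC)cc(CCCO)cc12
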